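(The data were generated by integration from invented constants, and the scatter is random.)

I decide to reckon this flask by the fraction of its gap still open, not by the target made.

| setting | green | flask |
|---|---|---|
| electrophile | 1 M | 1.0 M |
| free base | 1.2 M | 1.20 M |
| protonated nucleophile | 2 M | 2.00 M |
| remark | the very flask that is asked about, followed so far |  |
| time |  | 25 h |

green run (percent of the electrophile charged)

| time / h | target / % |
|---|---|
| 0.667 | 14.0 |
| 1.00 | 16.7 |
| 1.50 | 20.9 |
| 2.50 | 25.5 |
| 5.00 | 27.8 |
| 8.00 | 27.6 |

(standard deviation of a reading: 0.5 percentage points)

- the reaction counts as stopped when no species that holds the electrophile changes by six tenths of a point or more over the second half of the time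

* the state of affairs at 25 h: stopped, and by what, or still going (the free base has run out first / forward and back rates have come level / all of the electrophile has reacted / it is still moving)
* target at 25 h, in percent of the electrophile charged
* amount of target if the flask were left three thousand times as long, in percent of the electrophile charged

The last two readings, 27.8% and 27.6%, stand 0.2 percentage points apart with a scatter of 0.5 points, so I take their mean, 27.7%, as the plateau. But a plateau needs a test. Between the first reading and the one at 2.50 h, the open fraction falls from 49.5% to 7.94%, so it halves every 0.695 h. This is the gap half-life: the time in which the distance to the plateau, as a share of the plateau, halves. It is a relaxation half-life read from the readings. The asked time holds 36.0 of them, and at its halfway mark my open gap is worth 1.1 × 10⁻⁴ points, to be held against the margin of the stopping rule. So I read the plateau at 25 h.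

The forecast says forward and back rates have come level, with 27.7% (27% to 28.4%) at 25 h and 27.7% (26.8% to 28.6%) after the long wait: “That points to equilibrium.”

The flask gives forward and back rates have come level, with 27.6% at 25 h and 27.6% after the long wait.

    electrophile + nucleophile ⇌ acid set free + target (K = 0.770, k = 0.00260 L mol⁻¹ s⁻¹)
    nucleophile + acid set free ⇌ protonated nucleophile, settled at all times (K = 4000 L mol⁻¹)
    acid set free + free base ⇌ salt of the base (K = 120 L mol⁻¹, k = 0.0170 L mol⁻¹ s⁻¹)
    target ⇌ isomer of the product (K = 0.630, k = 6.50 × 10⁻⁴ s⁻¹)

The gap half-life puts 90.0% of the rise in target at 2.31 h, and this flask reaches that share of its conversion at 2.54 h. This flask stops with 55% of the electrophile and 26% of the free base still there, held in part by the back run from acid set free and target together with the falling free base; with the free base level held, conversion goes from 45.1% to 76.6%. If I lend this gap half-life to a neighbour flask charged with 3.0 M of free base, its open gap at the halfway mark is worth 1.9 × 10⁻⁴ points, and that neighbour flask reads 48.9% at 25 h, its end amount of 48.9%.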